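The synthesis rests on cutting two bonds of the anisole ring (ring A; C1' ether oxygen, C2' OMe, C3'/C5' Br) at once: the ether bond O–C1' and the neighbouring C2'–O bond. This traces ring A back to 3,5-dibromobenzyne. The feature exploited is that ring A carries its two oxygens on adjacent carbons C1' and C2', with the C3' bromine flanking C2', which is the pattern left when a nucleophile and then an electrophile add across a 3-bromoaryne. In one pot the aryloxide of ring B forms the ether at C1', and the C2' carbanion is borylated and oxidised to a hydroxyl. The precursors are a 2-iodoaryl 4-chlorobenzenesulfonate as aryne source and a benzyl-protected dibromocatechol as ring B.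

Key step: step 5

Remark: the second bromine of the ring B building block is introduced by a hydroxyl-directed method in a separate step, because an undirected second bromination could also go para to the benzyloxy group.

Step 1
Reactants: 1 2,4-dibromophenol
Product: 2 2,4-dibromo-6-iodophenol
Conditions: NIS (1.05 equiv), TsOH·H2O (10 mol %), MeCN, rt
Reagents that add atoms: N-iodosuccinimide, O=C1CCC(=O)N1I
Why: Electrophilic aromatic iodination: C6 is the only free carbon ortho or para to the hydroxyl of 1, so acid-activated NIS should iodinate there alone.

Step 2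
Reactants: 2 2,4-dibromo-6-iodophenol; 3 4-chlorobenzenesulfonyl chloride
Product: 4 2,4-dibromo-6-iodophenyl 4-chlorobenzenesulfonate
Conditions: Et3N (1.5 equiv), DMAP (5 mol %), CH2Cl2, 0 °C to rt
Reagents that add atoms: none
Why: O-Sulfonylation of a phenol under amine base with DMAP as sulfonyl-transfer catalyst; the acidic dihalophenol is fully ionised and its oxygen is the only nucleophilic site.

Step 3
Reactants: 5 2-(benzyloxy)phenol
Product: 6 2-(benzyloxy)-4-bromophenol
Conditions: NBS (1.0 equiv), MeCN, 0 °C, dark
Reagents that add atoms: N-bromosuccinimide, O=C1CCC(=O)N1Br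
Why: Electrophilic aromatic bromination: the free hydroxyl is a stronger para director than the benzyl ether, so one equivalent of NBS in a polar solvent should brominate C4, as it does for the corresponding methyl ether guaiacol.

Step 4
Reactants: 6 2-(benzyloxy)-4-bromophenol
Product: 7 2-(benzyloxy)-4,6-dibromophenol
Conditions: NBS (1.05 equiv), iPr2NH (10 mol %), CH2Cl2, 0 °C to rt, dark
Reagents that add atoms: N-bromosuccinimide, O=C1CCC(=O)N1Br
Why: Amine-catalysed ortho-bromination of a phenol: N-bromodiisopropylamine formed from NBS is held by a hydrogen bond to the hydroxyl and should deliver bromine to the one free ortho carbon C6 in preference to C5, which lies para to the benzyloxy group.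

Step 5
Reactants: 4 2,4-dibromo-6-iodophenyl 4-chlorobenzenesulfonate; 7 2-(benzyloxy)-4,6-dibromophenol
Product: 13 2-[2-(benzyloxy)-4,6-dibromophenoxy]-4,6-dibromophenol, via chloromagnesium aryloxide 8 (not isolated), via magnesiated sulfonate 9 (not isolated), via 3,5-dibromobenzyne 10 (not isolated), via arylmagnesium adduct 11 (not isolated), via dimethyl arylboronate 12 (not isolated)
Conditions: 7 (1.5 equiv), iPrMgCl (1.5 equiv), THF, 0 °C; separately 4 (1.0 equiv), iPrMgCl (1.0 equiv), THF, −78 °C; combine at −78 °C, warm to 0 °C; B(OMe)3 (3 equiv), −78 to 0 °C; AcOH, 30% aq H2O2, 0 °C to rt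
Reagents that add atoms: hydrogen peroxide, OO (oxygen of the new hydroxyl); trimethyl borate, COB(OC)OC (boron and methoxy groups reach only intermediate 12); isopropylmagnesium chloride, CC(C)[Mg]Cl (magnesium and chloride reach only intermediates 8, 9 and 11)
Why: Proposed new method: iodine–magnesium exchange at the iodine of 4, far faster than at either bromine, gives 9, whose ortho sulfonate leaves on warming to release aryne 10; aryloxide 8, whose ortho and para carbons are all substituted so that only oxygen can bond, adds to the aryne, and the resulting arylmagnesium 11 is captured by B(OMe)3 and oxidised with retention at carbon to the phenol. The closest known reactions are the three-component couplings of arynes from 2-iodoaryl sulfonates with magnesium thiolates or amides followed by an electrophile, and the addition of phenoxides to arynes made from silyl triflates; using an aryloxide in the magnesium manifold is the untested part. No ring is closed and no stereocentre is formed. The step needs attack at the aryne carbon remote from bromine (the future C1'), which the inductively withdrawing C3' bromine should secure by distorting the aryne and stabilising negative charge at the adjacent C2', with the bulk of bromine pushing the hindered aryloxide the same way. It also needs 11 to survive without ejecting bromide, for which the covalent carbon–magnesium bond and a temperature held at or below 0 °C are relied on, and it needs the aryne to be intercepted by 8 and not by 9, which the excess of 8 and the absence of free iPrMgCl during warming address.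

Step 6
Reactants: 13 2-[2-(benzyloxy)-4,6-dibromophenoxy]-4,6-dibromophenol
Product: 14 1-(benzyloxy)-3,5-dibromo-2-(3,5-dibromo-2-methoxyphenoxy)benzene
Conditions: MeI (1.5 equiv), K2CO3 (2 equiv), DMF, rt
Reagents that add atoms: iodomethane, CI
Why: Williamson ether synthesis: the acidic phenol flanked by bromine and aryloxy is deprotonated by K2CO3, and the small electrophile MeI should alkylate the only free oxygen.

Step 7
Reactants: 14 1-(benzyloxy)-3,5-dibromo-2-(3,5-dibromo-2-methoxyphenoxy)benzene
Product: 15 3,5-dibromo-2-(3,5-dibromo-2-methoxyphenoxy)phenol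
Conditions: BCl3 (2.5 equiv), C6HMe5 (3 equiv), CH2Cl2, −78 °C; H2O quench
Reagents that add atoms: none
Why: Lewis acid-mediated debenzylation with pentamethylbenzene as a non-basic benzyl cation trap: the benzyl C–O bond ionises at −78 °C, whereas the methyl ether, the diaryl ether and the C–Br bonds need far harsher conditions.

Compound list
1 | 2,4-dibromophenol | Oc1ccc(Br)cc1Br | starting material
2 | 2,4-dibromo-6-iodophenol | Oc1c(I)cc(Br)cc1Br | intermediate
3 | 4-chlorobenzenesulfonyl chloride | O=S(=O)(Cl)c1ccc(Cl)cc1 | starting material
4 | 2,4-dibromo-6-iodophenyl 4-chlorobenzenesulfonate | O=S(=O)(Oc1c(I)cc(Br)cc1Br)c1ccc(Cl)cc1 | intermediate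
5 | 2-(benzyloxy)phenol | Oc1ccccc1OCc1ccccc1 | starting material
6 | 2-(benzyloxy)-4-bromophenol | Oc1ccc(Br)cc1OCc1ccccc1 | intermediate
7 | 2-(benzyloxy)-4,6-dibromophenol | Oc1c(OCc2ccccc2)cc(Br)cc1Br | intermediate
8 | chloromagnesium 2-(benzyloxy)-4,6-dibromophenolate | Cl[Mg]Oc1c(OCc2ccccc2)cc(Br)cc1Br | intermediate
9 | 2,4-dibromo-6-(chloromagnesio)phenyl 4-chlorobenzenesulfonate | O=S(=O)(Oc1c([Mg]Cl)cc(Br)cc1Br)c1ccc(Cl)cc1 | intermediate
10 | 3,5-dibromobenzyne (3,5-dibromo-1,2-didehydrobenzene) | BrC1=CC(Br)=CC#C1 | intermediate
11 | {2-[2-(benzyloxy)-4,6-dibromophenoxy]-4,6-dibromophenyl}magnesium chloride | Cl[Mg]c1c(Br)cc(Br)cc1Oc1c(OCc2ccccc2)cc(Br)cc1Br | intermediate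
12 | dimethyl {2-[2-(benzyloxy)-4,6-dibromophenoxy]-4,6-dibromophenyl}boronate | COB(OC)c1c(Br)cc(Br)cc1Oc1c(OCc2ccccc2)cc(Br)cc1Br | intermediate
13 | 2-[2-(benzyloxy)-4,6-dibromophenoxy]-4,6-dibromophenol | Oc1c(Br)cc(Br)cc1Oc1c(OCc2ccccc2)cc(Br)cc1Br | intermediate
14 | 1-(benzyloxy)-3,5-dibromo-2-(3,5-dibromo-2-methoxyphenoxy)benzene | COc1c(Br)cc(Br)cc1Oc1c(OCc2ccccc2)cc(Br)cc1Br | intermediate
15 | 3,5-dibromo-2-(3,5-dibromo-2-methoxyphenoxy)phenol | COc1c(Br)cc(Br)cc1Oc1c(O)cc(Br)cc1Br | target

Total step count: 7
Longest linear sequence: 5 steps (steps 3, 4, 5, 6, 7 from 5; equally steps 1, 2, 5, 6, 7 from 1)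

Steps most likely to fail

Step 5. The hindered, weakly nucleophilic aryloxide may fail to intercept the aryne, so that the aryne is consumed by arylmagnesium 9 or oligomerises. The adduct 11 may also eject bromide before it is borylated, or the aryloxide may attack the sulfonate sulfur instead. The fallback is known chemistry, a metal-free O-arylation with a diaryliodonium salt; it sets out from 2 (used together with 7) and rejoins the route at 14. Phenol 2 is methylated (MeI, K2CO3, DMF) to 1,5-dibromo-3-iodo-2-methoxybenzene F1. Oxidation of its iodine to the trivalent state with mCPBA and TsOH·H2O, followed by 1,3,5-trimethoxybenzene, gives (3,5-dibromo-2-methoxyphenyl)(2,4,6-trimethoxyphenyl)iodonium 4-methylbenzenesulfonate F2. Phenol 7 with KOt-Bu in THF/toluene at rt to 40 °C should then be arylated on oxygen by F2, the electron-rich trimethoxyphenyl ligand staying on iodine. This gives 14 directly, so step 6 is skipped.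

Step 4. Bromination at C5, para to the benzyloxy group, may compete with hydroxyl-directed delivery to C6 and leave regioisomers that are hard to separate. The fallback sets out from 2 and rejoins at 7, with the position of the benzyloxy oxygen dictated by the iodine. Phenol 2 is protected (MOMCl, iPr2NEt, CH2Cl2) as 1,5-dibromo-3-iodo-2-(methoxymethoxy)benzene F3. Iodide-selective Ullmann-type C–O coupling with benzyl alcohol (CuI 10 mol %, 3,4,7,8-tetramethyl-1,10-phenanthroline, Cs2CO3, toluene, 80 °C) gives 1-(benzyloxy)-3,5-dibromo-2-(methoxymethoxy)benzene F4. HCl in MeOH then removes the acetal to give 7.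

Step 7. Complexation of BCl3 may cause partial loss of the flanked methyl ether, or the benzyl cation may re-attach to the liberated phenol ring. The fallback sets out from 14 and arrives at 15. The boron Lewis acid is replaced by protic acidolysis with a soft sulfur nucleophile (TFA, thioanisole, rt). The benzyl group is transferred to sulfur by a push–pull displacement at the benzylic carbon, a pathway closed to a methyl ether. No new compound arises on this path (F0).

Further compounds
F1 | step 5 | 1,5-dibromo-3-iodo-2-methoxybenzene | COc1c(I)cc(Br)cc1Br
F2 | step 5 | (3,5-dibromo-2-methoxyphenyl)(2,4,6-trimethoxyphenyl)iodonium 4-methylbenzenesulfonate | COc1cc(OC)c([I+]c2cc(Br)cc(Br)c2OC)c(OC)c1.Cc1ccc(cc1)S(=O)(=O)[O-]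
F3 | step 4 | 1,5-dibromo-3-iodo-2-(methoxymethoxy)benzene | COCOc1c(I)cc(Br)cc1Br
F4 | step 4 | 1-(benzyloxy)-3,5-dibromo-2-(methoxymethoxy)benzene | COCOc1c(OCc2ccccc2)cc(Br)cc1Br
F0 | step 7 | none | none
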